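**Plan**

Ring A is the benzene ring; the side chain is numbered C1′ (benzylic) to C16′.
- Cuts, in retrosynthetic order: C1′–C2′ together with C3′–CH3 (back to a terminal alkyne C2′≡C3′, AlMe3 and a benzylic chloride on ring A), then C4′–C5′ (propargylation of an enal), C14′=C15′ (cross-metathesis), C12′–C13′ (allylation of an enal), ending at geranyl acetate.
- Enabling feature: in C1′H2–C2′H=C3′(CH3)–C4′H2, the vinylic CH (C2′) is bonded to the benzylic carbon of ring A and the C3′ methyl is cis to C1′. This is the pattern left by syn-methylmetalation of a terminal alkyne followed by benzylation with retention, and the C5′ oxygen is homopropargylic to that alkyne.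
- Forward order: geranyl acetate → C8 oxidation → allylation (C12′) → prenyl terminus by metathesis → C1 enal → propargylation (C5′) → one-flask methylalumination/benzylation with the ring A chloride → global desilylation.
- Stereochemistry: C12′ (R) and C5′ (R) come from Re-face additions of allyl- and allenylboronate under the same chiral phosphoric acid; 6′E and 10′E come from geranyl acetate and E-selective SeO2 oxidation; 2′E comes from the syn-carbometalation.

Key step: step 13

Remark: (R)-TRIP is taken to expose the Re face of both enals, as it does with aromatic and α,β-unsaturated aldehydes; if the sense proves opposite, the (S) catalyst would be used in steps 6 and 11.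

**Route**

Step 1
Reactants: 1 4-methoxy-2-methylphenol
Product: 2 2-hydroxy-5-methoxy-3-methylbenzaldehyde
Conditions: MgCl2, Et3N, (CH2O)n, MeCN, reflux; 1 M HCl work-up
Reagents that add atoms: formaldehyde (as paraformaldehyde), C=O
Why: Magnesium-phenoxide-directed ortho-formylation (Casnati–Skattebøl reaction) should place CHO at the only free ortho position of ring A, a second equivalent of formaldehyde acting as the hydride acceptor.

Step 2
Reactants: 2 2-hydroxy-5-methoxy-3-methylbenzaldehyde
Product: 3 2-(tert-butyldimethylsilyloxy)-5-methoxy-3-methylbenzaldehyde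
Conditions: TBSCl, imidazole, DMF, rt to 40 °C
Reagents that add atoms: tert-butyldimethylsilyl chloride, CC(C)(C)[Si](C)(C)Cl
Why: Imidazole-promoted O-silylation masks the acidic phenol for the organoaluminium step as an ether that fluoride removes at the end.

Step 3
Reactants: 3 2-(tert-butyldimethylsilyloxy)-5-methoxy-3-methylbenzaldehyde
Product: 4 [2-(tert-butyldimethylsilyloxy)-5-methoxy-3-methylphenyl]methanol
Conditions: NaBH4, MeOH, 0 °C, short reaction time
Reagents that add atoms: none
Why: Borohydride reduction of the aldehyde in a protic medium at low temperature should give the benzylic alcohol before O-to-O silyl migration can compete.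

Step 4
Reactants: 4 [2-(tert-butyldimethylsilyloxy)-5-methoxy-3-methylphenyl]methanol
Product: 5 tert-butyl[2-(chloromethyl)-4-methoxy-6-methylphenoxy]dimethylsilane
Conditions: PPh3, N-chlorosuccinimide, CH2Cl2, 0 °C to rt
Reagents that add atoms: N-chlorosuccinimide, O=C1CCC(=O)N1Cl
Why: Appel-type chlorination through the alkoxyphosphonium salt is neutral and should convert the benzylic alcohol into the chloride without cleaving the aryl silyl ether.

Step 5
Reactants: 6 geranyl acetate [(2E)-3,7-dimethylocta-2,6-dien-1-yl acetate]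
Product: 8 (2E,6E)-3,7-dimethyl-8-oxoocta-2,6-dien-1-yl acetate, via 8-hydroxygeranyl acetate 7 (not isolated)
Conditions: SeO2 (cat.), t-BuOOH, salicylic acid (cat.), CH2Cl2, rt; work-up; crude, TEMPO (cat.), PhI(OAc)2, CH2Cl2, rt
Reagents that add atoms: tert-butyl hydroperoxide, CC(C)(C)OO
Why: SeO2/t-BuOOH allylic oxidation (ene reaction then [2,3]-sigmatropic shift) is selective for the E-methyl of the terminal trisubstituted alkene, and the TEMPO/PhI(OAc)2 oxidation should converge the alcohol/aldehyde mixture on the E-enal.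

Step 6
Reactants: 8 (2E,6E)-3,7-dimethyl-8-oxoocta-2,6-dien-1-yl acetate
Product: 9 (2E,6E,8R)-8-hydroxy-3,7-dimethylundeca-2,6,10-trien-1-yl acetate
Conditions: allylboronic acid pinacol ester, (R)-TRIP [(R)-3,3′-bis(2,4,6-triisopropylphenyl)-1,1′-binaphthyl-2,2′-diyl hydrogen phosphate] (5 mol%), toluene, −30 °C
Reagents that add atoms: allylboronic acid pinacol ester, C=CCB1OC(C)(C)C(C)(C)O1
Why: Chiral phosphoric acid-catalysed allylboration proceeds through a closed chair transition state in which the catalyst binds the boronate oxygen and the formyl hydrogen, which should expose the Re face of the α-branched enal and set 8R (C12′) under neutral conditions that spare the acetate.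

Step 7
Reactants: 9 (2E,6E,8R)-8-hydroxy-3,7-dimethylundeca-2,6,10-trien-1-yl acetate
Product: 10 (2E,6E,8R)-8-(tert-butyldimethylsilyloxy)-3,7-dimethylundeca-2,6,10-trien-1-yl acetate
Conditions: TBSCl, imidazole, DMF, rt
Reagents that add atoms: tert-butyldimethylsilyl chloride, CC(C)(C)[Si](C)(C)Cl
Why: Standard silylation protects the secondary allylic alcohol so that the later acetate cleavage, oxidation and organoaluminium steps see no free hydroxyl at C12′.

Step 8
Reactants: 10 (2E,6E,8R)-8-(tert-butyldimethylsilyloxy)-3,7-dimethylundeca-2,6,10-trien-1-yl acetate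
Product: 11 (2E,6E,8R)-8-(tert-butyldimethylsilyloxy)-3,7,11-trimethyldodeca-2,6,10-trien-1-yl acetate
Conditions: 2-methylbut-2-ene (large excess), second-generation Grubbs catalyst RuCl2(=CHPh)(PCy3)(H2IMes) (5 mol%), CH2Cl2, 35 °C
Reagents that add atoms: 2-methylbut-2-ene, CC=C(C)C
Why: Olefin cross-metathesis with 2-methylbut-2-ene should convert only the monosubstituted terminal alkene into the prenyl terminus, because the two trisubstituted alkenes are too hindered to enter the catalytic cycle.

Step 9
Reactants: 11 (2E,6E,8R)-8-(tert-butyldimethylsilyloxy)-3,7,11-trimethyldodeca-2,6,10-trien-1-yl acetate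
Product: 12 (2E,6E,8R)-8-(tert-butyldimethylsilyloxy)-3,7,11-trimethyldodeca-2,6,10-trien-1-ol
Conditions: K2CO3 (cat.), MeOH, rt
Reagents that add atoms: none
Why: Base-catalysed transesterification (methanolysis) removes the acetate while the secondary silyl ether is stable.

Step 10
Reactants: 12 (2E,6E,8R)-8-(tert-butyldimethylsilyloxy)-3,7,11-trimethyldodeca-2,6,10-trien-1-ol
Product: 13 (2E,6E,8R)-8-(tert-butyldimethylsilyloxy)-3,7,11-trimethyldodeca-2,6,10-trienal
Conditions: TEMPO (cat.), PhI(OAc)2, CH2Cl2, rt
Reagents that add atoms: none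
Why: Oxoammonium-mediated (TEMPO) oxidation of the primary allylic alcohol should give the E-enal without over-oxidation or E/Z isomerisation.

Step 11
Reactants: 13 (2E,6E,8R)-8-(tert-butyldimethylsilyloxy)-3,7,11-trimethyldodeca-2,6,10-trienal
Product: 14 (4R,5E,9E,11R)-11-(tert-butyldimethylsilyloxy)-6,10,14-trimethylpentadeca-5,9,13-trien-1-yn-4-ol
Conditions: allenylboronic acid pinacol ester, (R)-TRIP (10 mol%), 4 Å MS, toluene, −20 °C
Reagents that add atoms: allenylboronic acid pinacol ester, C=C=CB1OC(C)(C)C(C)(C)O1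
Why: Chiral phosphoric acid-catalysed propargylation transfers the allenylboronate by SE2′ through a six-membered transition state to the Re face of the enal, which should give the homopropargylic alcohol with 4R (C5′) and install the terminal alkyne needed for the key step.

Step 12
Reactants: 14 (4R,5E,9E,11R)-11-(tert-butyldimethylsilyloxy)-6,10,14-trimethylpentadeca-5,9,13-trien-1-yn-4-ol
Product: 15 (4R,5E,9E,11R)-4,11-bis(tert-butyldimethylsilyloxy)-6,10,14-trimethylpentadeca-5,9,13-trien-1-yne
Conditions: TBSCl, imidazole, DMF, rt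
Reagents that add atoms: tert-butyldimethylsilyl chloride, CC(C)(C)[Si](C)(C)Cl
Why: Standard silylation caps the homopropargylic hydroxyl so that methylalumination is not diverted by an aluminium alkoxide.

Step 13
Reactants: 15 (4R,5E,9E,11R)-4,11-bis(tert-butyldimethylsilyloxy)-6,10,14-trimethylpentadeca-5,9,13-trien-1-yne; 5 tert-butyl[2-(chloromethyl)-4-methoxy-6-methylphenoxy]dimethylsilane
Product: 17 tert-butyl{2-[(2E,5R,6E,10E,12R)-5,12-bis(tert-butyldimethylsilyloxy)-3,7,11,15-tetramethylhexadeca-2,6,10,14-tetraen-1-yl]-4-methoxy-6-methylphenoxy}dimethylsilane, via alkenyldimethylalane 16 (not isolated)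
Conditions: AlMe3 (2.5 equiv), Cp2ZrCl2 (0.3 equiv), H2O (1 equiv), CH2Cl2, −20 to 0 °C; volatiles removed; THF, 5, Pd(PPh3)4 (5 mol%), rt
Reagents that add atoms: trimethylaluminium, C[Al](C)C
Why: Zirconium-catalysed syn-methylalumination of the terminal alkyne (Negishi carboalumination) places the methyl on C3′ and aluminium on C2′ on the same side, giving alane 16; the benzylic C–Cl bond of 5 then adds oxidatively to zerovalent palladium, the alkenyl group passes from aluminium to palladium with retention, and reductive elimination forms C1′–C2′. The closest known reaction type is the one-flask carboalumination/palladium- or nickel-catalysed coupling of alkenylalanes with benzylic chlorides used to attach polyprenyl chains to arenes and quinones. No ring is closed and no stereocentre is formed; the new stereochemical element is the 2′E alkene, fixed by syn addition and retention in the coupling, so the C3′ methyl ends cis to C1′. Three components (alkyne, methyl, ring A benzyl unit) are joined, which creates the last trisubstituted alkene, its methyl branch and the arene–chain junction at once. The step needs regioselectivity (aluminium at the terminal carbon, the normal outcome for terminal alkynes including homopropargylic silyl ethers), chemoselectivity (trisubstituted alkenes do not carbometalate; alkenyl transfers in preference to methyl) and survival of the allylic silyl ethers and the benzylic chloride, which low-temperature water-accelerated carboalumination and the change to THF after stripping excess AlMe3 should secure.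

Step 14
Reactants: 17 tert-butyl{2-[(2E,5R,6E,10E,12R)-5,12-bis(tert-butyldimethylsilyloxy)-3,7,11,15-tetramethylhexadeca-2,6,10,14-tetraen-1-yl]-4-methoxy-6-methylphenoxy}dimethylsilane
Product: 18 2-[(2E,5R,6E,10E,12R)-5,12-dihydroxy-3,7,11,15-tetramethylhexadeca-2,6,10,14-tetraen-1-yl]-4-methoxy-6-methylphenol
Conditions: TBAF (4 equiv), THF, 0 °C to rt; aq. NH4Cl
Reagents that add atoms: none
Why: Fluoride-mediated desilylation should cleave the aryl and both secondary allylic silyl ethers in one operation without touching the alkenes or the two carbinol centres.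

**Compound list**

1 | 4-methoxy-2-methylphenol | COc1ccc(O)c(C)c1 | starting material
2 | 2-hydroxy-5-methoxy-3-methylbenzaldehyde | COc1cc(C)c(O)c(C=O)c1 | intermediate
3 | 2-(tert-butyldimethylsilyloxy)-5-methoxy-3-methylbenzaldehyde | COc1cc(C)c(O[Si](C)(C)C(C)(C)C)c(C=O)c1 | intermediate
4 | [2-(tert-butyldimethylsilyloxy)-5-methoxy-3-methylphenyl]methanol | COc1cc(C)c(O[Si](C)(C)C(C)(C)C)c(CO)c1 | intermediate
5 | tert-butyl[2-(chloromethyl)-4-methoxy-6-methylphenoxy]dimethylsilane | COc1cc(C)c(O[Si](C)(C)C(C)(C)C)c(CCl)c1 | intermediate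
6 | geranyl acetate, (2E)-3,7-dimethylocta-2,6-dien-1-yl acetate | CC(=O)OC/C=C(\C)CCC=C(C)C | starting material
7 | 8-hydroxygeranyl acetate, (2E,6E)-8-hydroxy-3,7-dimethylocta-2,6-dien-1-yl acetate | CC(=O)OC/C=C(\C)CC/C=C(\C)CO | intermediate
8 | (2E,6E)-3,7-dimethyl-8-oxoocta-2,6-dien-1-yl acetate | CC(=O)OC/C=C(\C)CC/C=C(\C)C=O | intermediate
9 | (2E,6E,8R)-8-hydroxy-3,7-dimethylundeca-2,6,10-trien-1-yl acetate | CC(=O)OC/C=C(\C)CC/C=C(\C)[C@H](O)CC=C | intermediate
10 | (2E,6E,8R)-8-(tert-butyldimethylsilyloxy)-3,7-dimethylundeca-2,6,10-trien-1-yl acetate | CC(=O)OC/C=C(\C)CC/C=C(\C)[C@H](O[Si](C)(C)C(C)(C)C)CC=C | intermediate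
11 | (2E,6E,8R)-8-(tert-butyldimethylsilyloxy)-3,7,11-trimethyldodeca-2,6,10-trien-1-yl acetate | CC(=O)OC/C=C(\C)CC/C=C(\C)[C@H](O[Si](C)(C)C(C)(C)C)CC=C(C)C | intermediate
12 | (2E,6E,8R)-8-(tert-butyldimethylsilyloxy)-3,7,11-trimethyldodeca-2,6,10-trien-1-ol | OC/C=C(\C)CC/C=C(\C)[C@H](O[Si](C)(C)C(C)(C)C)CC=C(C)C | intermediate
13 | (2E,6E,8R)-8-(tert-butyldimethylsilyloxy)-3,7,11-trimethyldodeca-2,6,10-trienal | O=C/C=C(\C)CC/C=C(\C)[C@H](O[Si](C)(C)C(C)(C)C)CC=C(C)C | intermediate
14 | (4R,5E,9E,11R)-11-(tert-butyldimethylsilyloxy)-6,10,14-trimethylpentadeca-5,9,13-trien-1-yn-4-ol | C#CC[C@@H](O)/C=C(\C)CC/C=C(\C)[C@H](O[Si](C)(C)C(C)(C)C)CC=C(C)C | intermediate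
15 | (4R,5E,9E,11R)-4,11-bis(tert-butyldimethylsilyloxy)-6,10,14-trimethylpentadeca-5,9,13-trien-1-yne | C#CC[C@@H](O[Si](C)(C)C(C)(C)C)/C=C(\C)CC/C=C(\C)[C@H](O[Si](C)(C)C(C)(C)C)CC=C(C)C | intermediate
16 | [(1E,4R,5E,9E,11R)-4,11-bis(tert-butyldimethylsilyloxy)-2,6,10,14-tetramethylpentadeca-1,5,9,13-tetraen-1-yl]dimethylalane | C[Al](C)/C=C(\C)C[C@@H](O[Si](C)(C)C(C)(C)C)/C=C(\C)CC/C=C(\C)[C@H](O[Si](C)(C)C(C)(C)C)CC=C(C)C | intermediate
17 | tert-butyl{2-[(2E,5R,6E,10E,12R)-5,12-bis(tert-butyldimethylsilyloxy)-3,7,11,15-tetramethylhexadeca-2,6,10,14-tetraen-1-yl]-4-methoxy-6-methylphenoxy}dimethylsilane | COc1cc(C)c(O[Si](C)(C)C(C)(C)C)c(C/C=C(\C)C[C@@H](O[Si](C)(C)C(C)(C)C)/C=C(\C)CC/C=C(\C)[C@H](O[Si](C)(C)C(C)(C)C)CC=C(C)C)c1 | intermediate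
18 | 2-[(2E,5R,6E,10E,12R)-5,12-dihydroxy-3,7,11,15-tetramethylhexadeca-2,6,10,14-tetraen-1-yl]-4-methoxy-6-methylphenol | COc1cc(C)c(O)c(C/C=C(\C)C[C@@H](O)/C=C(\C)CC/C=C(\C)[C@H](O)CC=C(C)C)c1 | target

**Step count and risks**

Total step count: 14. Longest linear sequence: 10 steps (steps 5 to 14, from geranyl acetate); the arene branch (steps 1 to 4) joins at step 13.

Steps most likely to fail:

Step 13. Residual Lewis-acidic aluminium species may ionise the benzylic chloride or the allylic silyl ethers, or alkenyl transfer to palladium may be slow enough for the alane to decompose. The fallback sets out from 15 and 5 and returns at 17. The same zirconium-catalysed methylalumination of 15 is quenched with I2 (THF, −30 °C) to give the (1E)-alkenyl iodide F1, which is isolated. Separately, 5 is treated with zinc dust and LiCl in THF to give the benzylzinc chloride F2. Negishi coupling of F1 with F2 (Pd(OAc)2, SPhos, THF, rt) should then give 17. The polarity of the partners is reversed and no aluminium is present when C1′–C2′ is formed.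

Step 11. Facial selectivity may erode with the β,β-disubstituted enal, and some allenyl carbinol may form by direct rather than SE2′ transfer. The fallback sets out from 13 and returns at 15, replacing steps 11 and 12. The titanium enolate of (S)-3-acetyl-4-isopropyl-1,3-thiazolidine-2-thione (TiCl4, i-Pr2NEt, CH2Cl2, −78 °C) should add to 13 through a chelated chair transition state on the face anti to the isopropyl group, giving the (3R)-acetate aldol F3. Silylation (TBSOTf, 2,6-lutidine, CH2Cl2, −78 °C) gives the silyl ether F4. Reduction with i-Bu2AlH (CH2Cl2, −78 °C) releases the auxiliary and gives the β-silyloxy aldehyde F5. Ohira–Bestmann homologation (dimethyl (1-diazo-2-oxopropyl)phosphonate, K2CO3, MeOH, 0 °C to rt) converts F5 into alkyne 15.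

Step 6. Facial selectivity in the allylboration may be poor with the α-branched enal. The fallback sets out from 8 and returns at 9. Barbier allylation (allyl bromide, zinc dust, THF/aq. NH4Cl, rt) gives the racemic homoallylic alcohol F6. Dess–Martin oxidation (NaHCO3, CH2Cl2, 0 °C) gives the dienone F7. Corey–Bakshi–Shibata reduction ((S)-2-methyl-CBS-oxazaborolidine (cat.), catecholborane, toluene, −78 °C), with the α-methylalkenyl group acting as the large substituent, should give the (8R)-alcohol 9. Stereocontrol thus moves from C–C bond formation to a reagent-controlled ketone reduction.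

Further compounds
F1 | step 13 | (1E,4R,5E,9E,11R)-4,11-bis(tert-butyldimethylsilyloxy)-1-iodo-2,6,10,14-tetramethylpentadeca-1,5,9,13-tetraene | I/C=C(\C)C[C@@H](O[Si](C)(C)C(C)(C)C)/C=C(\C)CC/C=C(\C)[C@H](O[Si](C)(C)C(C)(C)C)CC=C(C)C
F2 | step 13 | {[2-(tert-butyldimethylsilyloxy)-5-methoxy-3-methylphenyl]methyl}zinc chloride | COc1cc(C)c(O[Si](C)(C)C(C)(C)C)c(C[Zn]Cl)c1
F3 | step 11 | (3R,4E,8E,10R)-10-(tert-butyldimethylsilyloxy)-3-hydroxy-1-[(4S)-4-isopropyl-2-thioxo-1,3-thiazolidin-3-yl]-5,9,13-trimethyltetradeca-4,8,12-trien-1-one | O=C(C[C@@H](O)/C=C(\C)CC/C=C(\C)[C@H](O[Si](C)(C)C(C)(C)C)CC=C(C)C)N1[C@@H](C(C)C)CSC1=S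
F4 | step 11 | (3R,4E,8E,10R)-3,10-bis(tert-butyldimethylsilyloxy)-1-[(4S)-4-isopropyl-2-thioxo-1,3-thiazolidin-3-yl]-5,9,13-trimethyltetradeca-4,8,12-trien-1-one | O=C(C[C@@H](O[Si](C)(C)C(C)(C)C)/C=C(\C)CC/C=C(\C)[C@H](O[Si](C)(C)C(C)(C)C)CC=C(C)C)N1[C@@H](C(C)C)CSC1=S
F5 | step 11 | (3R,4E,8E,10R)-3,10-bis(tert-butyldimethylsilyloxy)-5,9,13-trimethyltetradeca-4,8,12-trienal | O=CC[C@@H](O[Si](C)(C)C(C)(C)C)/C=C(\C)CC/C=C(\C)[C@H](O[Si](C)(C)C(C)(C)C)CC=C(C)C
F6 | step 6 | racemic (2E,6E)-8-hydroxy-3,7-dimethylundeca-2,6,10-trien-1-yl acetate | CC(=O)OC/C=C(\C)CC/C=C(\C)C(O)CC=C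
F7 | step 6 | (2E,6E)-3,7-dimethyl-8-oxoundeca-2,6,10-trien-1-yl acetate | CC(=O)OC/C=C(\C)CC/C=C(\C)C(=O)CC=C
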